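The target forms in solution from dissolved starting material, which comes off the solid substrate, so the flask holds a slurry whose liquid is followed here.

the same everywhere: solid substrate 1.5 M
- theta: the very flask that is asked about, followed so far
- flask: time 50 min

theta run (percent of the solid substrate charged)

| time / min | target / % | starting material / % |
|---|---|---|
| 0.500 | 0 | 1.2 |
| 0.667 | 0.6 | 1.7 |
| 1.00 | 0.2 | 1.8 |
| 1.50 | 0.3 | 3.5 |
| 2.50 | 0.4 | 4.9 |
| 4.00 | 0.6 | 7.3 |
| 6.00 | 1.9 | 9.1 |

(readings scatter by 0.5 percentage points)

- given per volume of solution although it is solid: solid substrate
- on the list of suspects stand: starting material <-> target; solid substrate <-> starting material; target <-> isomer of the product A; isomer of the product A <-> isomer of the product B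
- at the start none of the solid substrate is in solution
- starting material means what is dissolved; the solid is not counted in it

1. target at 50 min, in percent of the solid substrate charged
2. concentration of starting material in solution at 25 min, in percent of saturation
3. the change that raises the amount of target at 50 min, in percent of the solid substrate charged most ("none" if none brings more than 2 percentage points) (blue / amber / none)
4. amount of target at 50 min, in percent of the solid substrate charged, after blue

- blue: doubling the solubility of the solid substrate, all else as stated
- amber: doubling the dissolution coefficient of the solid substrate, all else as stated

The quantity to carry is ρ, the ratio of target to dissolved starting material, read from the latest point of the theta run at 6.00 min as 0.209; both readings behind it scatter by 0.5 percentage points, and the theta reading at 4.00 min gives 0.0822, so ρ is a loose reading. This reckoning, which is separate from the forecast, treats ρ as a pre-equilibrium: target stands at ρ times starting material. With the isomers left aside, target then makes up 17.3% of what has dissolved.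

The forecast gives 27% (17% to 38%) target, 72% (55% to 88%) of saturation, blue as the best change, and 50% (32% to 72%) after blue. Its ground: “The target follows the integral of the dissolved material”. Its central target, a share of the charge, stands above that share of the dissolved part.

The flask gives 7.94% target and 60.1% of saturation. Blue gains 7.9 points and amber 1.4 points, so blue is best, reaching 15.9%.

    starting material ⇌ target (K = 0.210, k = 0.110 min⁻¹)
    solid substrate ⇌ starting material, rate k2*(cs2 - [starting material]) while solid is left; crystals form when [starting material] > cs2 (solubility = 0.700 M, k = 0.0459 min⁻¹)
    target ⇌ isomer of the product A (K = 0.136, k = 0.0888 min⁻¹)
    isomer of the product A ⇌ isomer of the product B (K = 2.60, k = 0.0635 min⁻¹)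

At 50.0 min the asked flask holds 38.7% starting material, and ρ times that is 8.09%, beside 7.94% target in the flask. The pair relaxes with a half-life of 1.09 min, both ways together, short against 50 min. The neighbouring flask charged with 0.90 M of solid substrate holds 64.5% starting material at 50.0 min, so ρ gives 13.5%, and that flask holds 13.2% target.

(The data are calculated for an exercise, and the scatter is random.)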